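Start from one ratio in the summer flask, the flask asked about: the partner charged against what can claim it.

| setting | summer | dawn | flask |
|---|---|---|---|
| starting material | 0.20 M | 0.20 M | 0.20 M |
| second substrate | 1 equiv | 1 equiv | 1.00 equiv |
| partner | 1.1 equiv | 1.1 equiv | 1.10 equiv |
| protic impurity | 0.060 M | 0.060 M | 0.0600 M |
| free catalyst | 0.061 mol% | 0.03 mol% | 0.061 mol% |
| remark | the very flask that is asked about, followed so far | run made earlier |  |
| time |  |  | 3.0 h |

| run | time / min | target / % | starting material / % |
|---|---|---|---|
| summer | 8.00 | 22.5 | 54.8 |
| summer | 20.0 | 34.5 | 37.3 |
| summer | 40.0 | 41.8 | 28.4 |
| summer | 60.0 | 43.7 | 25.9 |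
| summer | 80.0 | 44.4 | 25.2 |
| summer | 120 | 45.2 | 24.9 |
| dawn | 1.00 | 2.2 | 91.9 |
| dawn | 2.00 | 4.2 | 84.6 |
| dawn | 3.00 | 5.7 | 79.8 |
| dawn | 5.00 | 9.3 | 71.6 |
| dawn | 8.00 | 13.0 | 63.4 |
| dawn | 15.0 | 19.8 | 52.3 |

(readings scatter by 0.3 percentage points)

- east: at 3.0 h add partner, 50.0 % of the amount charged, then wait 3.0 h
- north-west: change nothing and wait 3.0 h more
- north: at 3.0 h add free catalyst, 100 % of the amount charged, then wait 3.0 h
- south-east: at 3.0 h take out 90 % of the target then present, then wait 3.0 h

- target, in percent of the starting material first charged, at 3.0 h
- the remedy with the largest gain of target, or "none" below 2 percentage points (east / north-west / north / south-east / none)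
- target present, with what was taken out counted in, in percent of the starting material first charged, after north-west
- target present, with what was taken out counted in, in percent of the starting material first charged, after south-east

- removed target is counted in
- what was read earlier has a scatter of 0.3 percentage points, one standard deviation
- additions bring no volume worth counting

At 120 min the summer readings of target and starting material together stop 29.9 % short of the charge. The protic impurity was charged at 30.0 % of the starting material, so I take it that the impurity removes that share mole for mole and leaves 70.0 % able to become target. Target stalls near 45.2 % although 1.10 equiv of partner was charged, so I suppose that the second substrate takes partner one for one as well. That makes the claims on partner 1.70 on the same scale. As the zero of the scale I use the symmetric case, a selectivity factor of one, in which each claimant gets the same share of what it holds. That share is the partner ration f, the partner charged divided by the summed claims, 0.647.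

Turn the question round: for the stall to be anything but a shortage of partner, the limiting reagent here, f would have to reach one, and this flask stands at 0.647, with a shortfall of 0.600 in equivalents of partner, the claims minus the partner charged. My target is then f times the free share, 45.3 %, which comes from the charges, while 45.2 % comes from a reading. The ration holds neither catalyst nor time, so I expect nothing from north-west or north, and taking target out returns no partner, so south-east stays at 45.3 % with the removed target counted in. East brings 0.550, less than the shortfall, so f rises to 0.971 and I expect a gain of 23 percentage points, and I choose east.

The forecast gives 45.3 % now, 45.3 % after north-west and 58 % after south-east, and it chooses south-east, holding that “the plateau is equilibrium, not a dead catalyst”.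

The flask gives 44.9 % at 3.0 h, 44.9 % after north-west and 44.9 % after south-east, and the best remedy is east, with a gain of 21 points, against 0 points for north.

    partner + catalyst intermediate A → free catalyst + target (k = 1570 M⁻¹ min⁻¹)
    partner + catalyst intermediate B → free catalyst + second product (k = 1030 M⁻¹ min⁻¹)
    second substrate + free catalyst ⇌ catalyst intermediate B (K = 5.04 M⁻¹, k = 35600 M⁻¹ min⁻¹)
    starting material + protic impurity → quenched substrate (k = 1.21 M⁻¹ min⁻¹)
    starting material + free catalyst ⇌ catalyst intermediate A (K = 2.88 M⁻¹, k = 18500 M⁻¹ min⁻¹)

In the summer flask at 180 min, second substrate stands at 34.9 % of its own charge, where one minus f gives 35.3 %, and partner is down to 0.00852 % of its own charge. The neighbour flask charged with 4.00 equiv of second substrate has a ration of 0.234, which gives 16.4 % target and 76.6 % of its second substrate left. At 180 min that neighbour holds 16.3 % target, of its second substrate 76.6 % is left, and partner stands at 0 %.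

The earlier runs and the new flask are simulated on assumed constants, noise included.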